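Ring B is not coupled to ring A; it is grown on the C2 oxygen of ring A. Its contiguous atoms C1' (carboxyl), C6' (hydroxyl), C5' (H) and C4' (methyl) are C3 to C6 of a 4-oxygenated 6-methyl-2-pyranone-3-carboxylate, and C2'–C3' is the triple bond of an ethynyl ether. One thermal operation forms C1'–C2' and C3'–C4', expels CO2 and delivers the complete diaryl ether at the aromatic oxidation level. The precursors are a tert-butyl 2-(ethynyloxy)benzoate that carries every ring A substituent, chlorine included, and a pyranone protected only by benzyl groups, so that one base-free Lewis acid step finishes the synthesis.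

Key step: step 11

Remark: 3-chloro-2,4-dihydroxybenzaldehyde is taken as a catalogue compound. Ring A is numbered from the carboxyl-bearing carbon (C1; C2 ether, C3 OH, C4 Cl, C5 OMe), and ring B carries primes.

Remark: chlorine is bought in with 1, so no halogen exchange or late chlorination is needed. The ring B carboxyl and hydroxyl are masked as benzyl ester and benzyl ether. A 2,6-disubstituted methyl benzoate would call for hot hydroxide or iodide, under which the ring B acid may decarboxylate and the C3 phenoxide of ring A may start a Smiles rearrangement.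

Step 1
Reactants: 1 3-chloro-2,4-dihydroxybenzaldehyde
Product: 2 3-chloro-2-hydroxy-4-methoxybenzaldehyde
Conditions: MeI (1.05 equiv), K2CO3, acetone, rt
Reagents that add atoms: iodomethane, CI
Why: Williamson methylation should be selective because the C2 hydroxyl is held in a hydrogen bond to the aldehyde, so the more acidic C4 phenoxide forms and reacts first.

Step 2
Reactants: 2 3-chloro-2-hydroxy-4-methoxybenzaldehyde
Product: 3 2-(benzyloxy)-3-chloro-4-methoxybenzaldehyde
Conditions: BnBr, K2CO3, DMF, 60 °C
Reagents that add atoms: benzyl bromide, BrCc1ccccc1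
Why: Williamson benzylation of the remaining chelated phenol under slightly more forcing conditions installs the group that later protects O3 of ring A.

Step 3
Reactants: 3 2-(benzyloxy)-3-chloro-4-methoxybenzaldehyde
Product: 5 2-(benzyloxy)-3-chloro-4-methoxyphenol, via aryl formate 4 (not isolated)
Conditions: mCPBA, CH2Cl2, 0 °C to rt; aq. NaHCO3 wash; then K2CO3 (cat.), MeOH, rt
Reagents that add atoms: 3-chloroperoxybenzoic acid, OOC(=O)c1cccc(Cl)c1
Why: Baeyer–Villiger oxidation of an ortho,para-dialkoxybenzaldehyde proceeds with aryl migration to the formate, which methanol then transesterifies to the phenol that becomes O2 of ring A.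

Step 4
Reactants: 5 2-(benzyloxy)-3-chloro-4-methoxyphenol
Product: 6 3-(benzyloxy)-4-chloro-2-hydroxy-5-methoxybenzaldehyde
Conditions: MgCl2, Et3N, (CH2O)n, MeCN, reflux; 1 M HCl work-up
Reagents that add atoms: paraformaldehyde (as formaldehyde), C=O
Why: Casnati–Skattebøl ortho-formylation runs through a magnesium phenoxide–formaldehyde chelate and can therefore only reach the single free ortho position, which places the C1 carbon next to O2.

Step 5
Reactants: 6 3-(benzyloxy)-4-chloro-2-hydroxy-5-methoxybenzaldehyde
Product: 7 3-(benzyloxy)-4-chloro-2-hydroxy-5-methoxybenzoic acid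
Conditions: NaClO2, NaH2PO4, 2-methyl-2-butene (excess), t-BuOH/H2O, rt
Reagents that add atoms: sodium chlorite, [Na+].[O-]Cl=O
Why: Lindgren–Pinnick oxidation converts the aldehyde into the acid in the presence of the free phenol, since the alkene scavenger removes HOCl before it can chlorinate C6.

Step 6
Reactants: 7 3-(benzyloxy)-4-chloro-2-hydroxy-5-methoxybenzoic acid
Product: 8 tert-butyl 3-(benzyloxy)-4-chloro-2-hydroxy-5-methoxybenzoate
Conditions: Me2NCH(Ot-Bu)2, toluene, 80 °C
Reagents that add atoms: N,N-dimethylformamide di-tert-butyl acetal, CN(C)C(OC(C)(C)C)OC(C)(C)C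
Why: Esterification with a formamide acetal alkylates the carboxylate through a tert-butyl cation ion pair and should leave the chelated, far less acidic phenol free.

Step 7
Reactants: 8 tert-butyl 3-(benzyloxy)-4-chloro-2-hydroxy-5-methoxybenzoate; 9 trichloroethylene
Product: 11 tert-butyl 3-(benzyloxy)-4-chloro-2-{[(E)-1,2-dichloroethenyl]oxy}-5-methoxybenzoate, via dichloroacetylene 10 (not isolated)
Conditions: K2CO3, DMF, 70 °C
Reagents that add atoms: none
Why: Base-induced dehydrochlorination of trichloroethylene gives dichloroacetylene in solution, and anti addition of the hindered phenoxide to this slim electrophile should give the (E)-dichlorovinyl ether, the standard entry to ynol ethers.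

Step 8
Reactants: 11 tert-butyl 3-(benzyloxy)-4-chloro-2-{[(E)-1,2-dichloroethenyl]oxy}-5-methoxybenzoate
Product: 14 tert-butyl 3-(benzyloxy)-4-chloro-2-(ethynyloxy)-5-methoxybenzoate, via chloroethynyl ether 12 (not isolated), via lithium acetylide 13 (not isolated)
Conditions: n-BuLi (2.1 equiv), THF, −90 °C; H2O/THF quench at −78 °C
Reagents that add atoms: none
Why: Deprotonation with chloride loss followed by chlorine–lithium exchange is the standard conversion of dichlorovinyl ethers into ynol ethers, and both events should be fast enough at −90 °C to outrun addition of n-BuLi to the ortho-shielded tert-butyl ester.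

Step 9
Reactants: 15 dibenzyl malonate; 16 2,2,6-trimethyl-4H-1,3-dioxin-4-one
Product: 19 benzyl 4-hydroxy-6-methyl-2-oxo-2H-pyran-3-carboxylate, via acetylketene 17 (not isolated), via acetoacetylmalonate 18 (not isolated)
Conditions: NaH, THF/toluene, 0 °C; then 16, 105 °C; 1 M HCl work-up
Reagents that add atoms: none
Why: Thermal retro-[4+2] of the dioxinone releases acetylketene, which C-acylates the malonate enolate, and the ketone enol of the adduct lactonises onto one ester, the acylation–cyclocondensation known for diketene and sodiomalonates.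

Step 10
Reactants: 19 benzyl 4-hydroxy-6-methyl-2-oxo-2H-pyran-3-carboxylate
Product: 20 benzyl 4-(benzyloxy)-6-methyl-2-oxo-2H-pyran-3-carboxylate
Conditions: BnOH, PPh3, DIAD, THF, 0 °C to rt
Reagents that add atoms: benzyl alcohol, OCc1ccccc1
Why: Mitsunobu alkylation of acidic 4-hydroxy-2-pyranones takes place at O4 and so avoids the 2-alkoxy-4-pyranone isomer that ambident alkylation with halides may give.

Step 11
Reactants: 14 tert-butyl 3-(benzyloxy)-4-chloro-2-(ethynyloxy)-5-methoxybenzoate; 20 benzyl 4-(benzyloxy)-6-methyl-2-oxo-2H-pyran-3-carboxylate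
Product: 22 tert-butyl 3-(benzyloxy)-2-{3-(benzyloxy)-2-[(benzyloxy)carbonyl]-5-methylphenoxy}-4-chloro-5-methoxybenzoate, via bridged lactone adduct 21 (not isolated)
Conditions: 20 (3 equiv), mesitylene, 150 °C, slow addition of 14, BHT (cat.), Ar, base-washed glassware
Reagents that add atoms: none
Why: The diene C3=C4–C5=C6 of 20, made electron-poor by the lactone carbonyl and the C3 ester, should undergo an asynchronous inverse-demand [4+2] cycloaddition in which the nucleophilic terminal CH of ynol ether 14 bonds to C6 and the oxygen-bearing carbon to C3, after which the strained bridged lactone 21 loses CO2 by retro-[4+2] and aromatises irreversibly. The closest known reaction type is the Diels–Alder/decarboxylation of 2-pyranone-3-carboxylates with alkoxyalkynes, ynamines and ketene acetals, run here on an aryl ynol ether. Ring B is closed by an intermolecular two-bond [4+2] annulation (four pyranone carbons plus two alkyne carbons), so no ring-size question arises, and the two bridgehead stereocentres of 21 vanish on aromatisation, leaving none to control. The one selectivity needed is regiochemical: C6 is the terminus of the vinylogous acceptor system of both carbonyl groups while C4 is deactivated by its benzyloxy donor, and the ynol ether oxygen polarises the alkyne toward its CH end, so the matched orientation puts the aryloxy group next to the ester (C2') and the CH next to the methyl-bearing carbon (C3' beside C4'). Excess diene and slow addition keep the concentration of 14 low and hold back its self-reaction, and aprotic acid-free conditions protect the ynol ether and the tert-butyl ester.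

Step 12
Reactants: 22 tert-butyl 3-(benzyloxy)-2-{3-(benzyloxy)-2-[(benzyloxy)carbonyl]-5-methylphenoxy}-4-chloro-5-methoxybenzoate
Product: 23 2-(2-carboxy-3-hydroxy-5-methylphenoxy)-4-chloro-3-hydroxy-5-methoxybenzoic acid (CNP0310398.0)
Conditions: BCl3 (excess), C6HMe5, CH2Cl2, −78 to 0 °C; MeOH, then H2O
Reagents that add atoms: none
Why: Lewis acid dealkylation with BCl3 ionises the three O–benzyl bonds and the O–tert-butyl bond while pentamethylbenzene traps the benzyl cations, the ring A methyl ether with no neighbouring carbonyl for chelation should be retained, and neither base nor heat reaches the decarboxylation-prone ring B acid.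

Compound list
1 | 3-chloro-2,4-dihydroxybenzaldehyde | O=Cc1ccc(O)c(Cl)c1O | starting material
2 | 3-chloro-2-hydroxy-4-methoxybenzaldehyde | O=Cc1ccc(OC)c(Cl)c1O | intermediate
3 | 2-(benzyloxy)-3-chloro-4-methoxybenzaldehyde | O=Cc1ccc(OC)c(Cl)c1OCc1ccccc1 | intermediate
4 | 2-(benzyloxy)-3-chloro-4-methoxyphenyl formate (not isolated) | O=COc1ccc(OC)c(Cl)c1OCc1ccccc1 | intermediate
5 | 2-(benzyloxy)-3-chloro-4-methoxyphenol | Oc1ccc(OC)c(Cl)c1OCc1ccccc1 | intermediate
6 | 3-(benzyloxy)-4-chloro-2-hydroxy-5-methoxybenzaldehyde | O=Cc1cc(OC)c(Cl)c(OCc2ccccc2)c1O | intermediate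
7 | 3-(benzyloxy)-4-chloro-2-hydroxy-5-methoxybenzoic acid | OC(=O)c1cc(OC)c(Cl)c(OCc2ccccc2)c1O | intermediate
8 | tert-butyl 3-(benzyloxy)-4-chloro-2-hydroxy-5-methoxybenzoate | CC(C)(C)OC(=O)c1cc(OC)c(Cl)c(OCc2ccccc2)c1O | intermediate
9 | trichloroethylene | ClC=C(Cl)Cl | starting material
10 | dichloroacetylene (not isolated) | ClC#CCl | intermediate
11 | tert-butyl 3-(benzyloxy)-4-chloro-2-{[(E)-1,2-dichloroethenyl]oxy}-5-methoxybenzoate | CC(C)(C)OC(=O)c1cc(OC)c(Cl)c(OCc2ccccc2)c1O/C(Cl)=C\Cl | intermediate
12 | tert-butyl 3-(benzyloxy)-4-chloro-2-[(chloroethynyl)oxy]-5-methoxybenzoate (not isolated) | CC(C)(C)OC(=O)c1cc(OC)c(Cl)c(OCc2ccccc2)c1OC#CCl | intermediate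
13 | lithium acetylide of 14 (not isolated) | CC(C)(C)OC(=O)c1cc(OC)c(Cl)c(OCc2ccccc2)c1OC#C[Li] | intermediate
14 | tert-butyl 3-(benzyloxy)-4-chloro-2-(ethynyloxy)-5-methoxybenzoate | CC(C)(C)OC(=O)c1cc(OC)c(Cl)c(OCc2ccccc2)c1OC#C | intermediate
15 | dibenzyl malonate | O=C(CC(=O)OCc1ccccc1)OCc1ccccc1 | starting material
16 | 2,2,6-trimethyl-4H-1,3-dioxin-4-one | CC1=CC(=O)OC(C)(C)O1 | starting material
17 | acetylketene (not isolated) | CC(=O)C=C=O | intermediate
18 | dibenzyl 2-(3-oxobutanoyl)propanedioate (not isolated) | CC(=O)CC(=O)C(C(=O)OCc1ccccc1)C(=O)OCc1ccccc1 | intermediate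
19 | benzyl 4-hydroxy-6-methyl-2-oxo-2H-pyran-3-carboxylate | CC1=CC(O)=C(C(=O)OCc2ccccc2)C(=O)O1 | intermediate
20 | benzyl 4-(benzyloxy)-6-methyl-2-oxo-2H-pyran-3-carboxylate | CC1=CC(OCc2ccccc2)=C(C(=O)OCc2ccccc2)C(=O)O1 | intermediate
21 | tert-butyl 3-(benzyloxy)-2-({8-(benzyloxy)-4-[(benzyloxy)carbonyl]-1-methyl-3-oxo-2-oxabicyclo[2.2.2]octa-5,7-dien-5-yl}oxy)-4-chloro-5-methoxybenzoate (racemic, not isolated) | CC12OC(=O)C(C(=O)OCc3ccccc3)(C(OCc3ccccc3)=C1)C(Oc1c(OCc3ccccc3)c(Cl)c(OC)cc1C(=O)OC(C)(C)C)=C2 | intermediate
22 | tert-butyl 3-(benzyloxy)-2-{3-(benzyloxy)-2-[(benzyloxy)carbonyl]-5-methylphenoxy}-4-chloro-5-methoxybenzoate | CC(C)(C)OC(=O)c1cc(OC)c(Cl)c(OCc2ccccc2)c1Oc1cc(C)cc(OCc2ccccc2)c1C(=O)OCc1ccccc1 | intermediate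
23 | 2-(2-carboxy-3-hydroxy-5-methylphenoxy)-4-chloro-3-hydroxy-5-methoxybenzoic acid | COc1cc(C(=O)O)c(Oc2cc(C)cc(O)c2C(=O)O)c(O)c1Cl | target

Total step count: 12
Longest linear sequence: 10 steps (steps 1 to 8, 11 and 12)

Steps most likely to fail

Step 11. The benzyloxy donor at C4 and the methyl group at C6 may slow the cycloaddition so far that self-reaction or adventitious hydration consumes the ethynyl ether first. The fallback makes the ether bond by cross-coupling instead of annulation and sets out from phenol 8. Commercial 2,6-dihydroxy-4-methylbenzoic acid is benzylated on the carboxyl group and on one hydroxyl (BnBr, K2CO3, DMF) to benzyl 2-(benzyloxy)-6-hydroxy-4-methylbenzoate F1. The remaining chelated phenol is sulfonylated (Tf2O, pyridine, CH2Cl2) to benzyl 2-(benzyloxy)-4-methyl-6-{[(trifluoromethyl)sulfonyl]oxy}benzoate F2. Buchwald–Hartwig etherification of F2 with 8 (Pd(OAc)2, t-BuXPhos, K3PO4, toluene, 100 °C) comes back to the route at 22.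

Step 8. n-BuLi may add to the ester, or the lithiated vinyl ether may expel the stabilised salicylate-type phenoxide, which would reverse step 7. The fallback uses no organolithium and sets out from phenol 8. Chan–Lam vinylation (2,4,6-trivinylcyclotriboroxane–pyridine complex, Cu(OAc)2, pyridine, CH2Cl2, air) gives tert-butyl 3-(benzyloxy)-4-chloro-2-(ethenyloxy)-5-methoxybenzoate F3. Addition of Br2 in CH2Cl2 at −78 °C gives tert-butyl 3-(benzyloxy)-4-chloro-2-(1,2-dibromoethoxy)-5-methoxybenzoate F4. DBU removes the first HBr to give tert-butyl 3-(benzyloxy)-2-{[(Z)-2-bromoethenyl]oxy}-4-chloro-5-methoxybenzoate F5. KOt-Bu in THF, which is degenerate toward the tert-butyl ester, effects the second, anti dehydrobromination and comes back to the route at 14.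

Step 12. The benzyl ester may be cleaved incompletely at low temperature, or the ring A methyl ether may be partly lost once the mixture is warmed to force that cleavage. The fallback splits the task between hydrogenolysis and a Brønsted acid and sets out from 22. Treatment with H2 (1 atm) and Pd/C in EtOAc at rt without base, stopped after uptake of three equivalents to spare the aryl chloride, gives 2-[6-(tert-butoxycarbonyl)-3-chloro-2-hydroxy-4-methoxyphenoxy]-6-hydroxy-4-methylbenzoic acid F6. TFA in CH2Cl2 at 0 °C then removes the tert-butyl group and comes back to the route at 23.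

Further compounds
F1 | step 11 | benzyl 2-(benzyloxy)-6-hydroxy-4-methylbenzoate | Cc1cc(O)c(C(=O)OCc2ccccc2)c(OCc2ccccc2)c1
F2 | step 11 | benzyl 2-(benzyloxy)-4-methyl-6-{[(trifluoromethyl)sulfonyl]oxy}benzoate | Cc1cc(OCc2ccccc2)c(C(=O)OCc2ccccc2)c(OS(=O)(=O)C(F)(F)F)c1
F3 | step 8 | tert-butyl 3-(benzyloxy)-4-chloro-2-(ethenyloxy)-5-methoxybenzoate | CC(C)(C)OC(=O)c1cc(OC)c(Cl)c(OCc2ccccc2)c1OC=C
F4 | step 8 | tert-butyl 3-(benzyloxy)-4-chloro-2-(1,2-dibromoethoxy)-5-methoxybenzoate (racemic) | CC(C)(C)OC(=O)c1cc(OC)c(Cl)c(OCc2ccccc2)c1OC(Br)CBr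
F5 | step 8 | tert-butyl 3-(benzyloxy)-2-{[(Z)-2-bromoethenyl]oxy}-4-chloro-5-methoxybenzoate | CC(C)(C)OC(=O)c1cc(OC)c(Cl)c(OCc2ccccc2)c1O/C=C\Br
F6 | step 12 | 2-[6-(tert-butoxycarbonyl)-3-chloro-2-hydroxy-4-methoxyphenoxy]-6-hydroxy-4-methylbenzoic acid | CC(C)(C)OC(=O)c1cc(OC)c(Cl)c(O)c1Oc1cc(C)cc(O)c1C(=O)O
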